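**Strategy.** The oxolane ring O6–C7–C1–C8–C5 of the 6-oxabicyclo[3.2.1]octane core is read as a γ-butyrolactone with C7 as carbonyl, which makes C5 a ketone carbon and C8 an enoate β-carbon. A samarium ketyl from a Roche-ester-derived ketone bearing a dioxolane-masked 3-oxobutyl chain adds to a 6-silyloxyhex-2-enoate and lactonises in the same operation, forging C5–C8 and O6–C7 and setting C5 and C8. The arm oxygen carries a bulky, non-coordinating silyl group so that Felkin–Anh approach, not a samarium chelate, selects the ketyl face. Allylation, a samarium Reformatsky aldol (C1–C2), lactone-to-ether reduction and B-alkyl Suzuki coupling with an irone-derived dienyl iodide finish the skeleton.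

Key step: step 6

Remark 1: C1–C8 and O6 are the positions of the 6-oxabicyclo[3.2.1]octane core of the target; "arm" is the propanal side chain on C5.
Remark 2: enantiopure cis-α-irone 24 with (1R,5S) ring configuration is assumed to be available from orris oil or by resolution of the commercial racemate.
Remark 3: the arm oxygen is a TBS ether and not a benzyl-type ether, because a six-membered samarium chelate through an ether oxygen would open the ketyl face anti to the α-methyl group and lead to the C5 epimer; the silyl ether also removes the need for a debenzylation in the presence of alkenes.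

Step 1
Reactants: 1 methyl (2R)-3-hydroxy-2-methylpropanoate (Roche ester)
Product: 2 methyl (2R)-3-[(tert-butyldimethylsilyl)oxy]-2-methylpropanoate
Conditions: TBSCl, imidazole, CH2Cl2, 0 °C → rt
Reagents that add atoms: tert-butyldimethylsilyl chloride, CC(C)(C)[Si](C)(C)Cl
Why: Imidazole-mediated silylation of a primary alcohol; the stereocenter is not touched.

Step 2
Reactants: 2 methyl (2R)-3-[(tert-butyldimethylsilyl)oxy]-2-methylpropanoate
Product: 3 (2R)-3-[(tert-butyldimethylsilyl)oxy]-N-methoxy-N,2-dimethylpropanamide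
Conditions: MeNH(OMe)·HCl, i-PrMgCl, THF, −20 → 0 °C
Reagents that add atoms: N,O-dimethylhydroxylamine hydrochloride, CNOC.Cl
Why: Aminolysis of the ester by the magnesium amide of N,O-dimethylhydroxylamine (Weinreb amide formation), a method that does not epimerise Roche-type esters.

Step 3
Reactants: 4 2-(2-bromoethyl)-2-methyl-1,3-dioxolane; 3 (2R)-3-[(tert-butyldimethylsilyl)oxy]-N-methoxy-N,2-dimethylpropanamide
Product: 6 (2R)-1-[(tert-butyldimethylsilyl)oxy]-2-methyl-5-(2-methyl-1,3-dioxolan-2-yl)pentan-3-one, via Grignard reagent 5 (not isolated)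
Conditions: 4, Mg, THF, 25 °C; then 3, 0 °C; aq. NH4Cl
Reagents that add atoms: none
Why: Weinreb ketone synthesis: the Grignard adduct stays as a chelated tetrahedral intermediate until work-up, so no over-addition occurs and the α-stereocenter is not exposed to base as a ketone.

Step 4
Reactants: 7 butane-1,4-diol
Product: 8 4-[(tert-butyldiphenylsilyl)oxy]butan-1-ol
Conditions: 7 (excess), TBDPSCl, imidazole, DMF, 0 °C → rt
Reagents that add atoms: tert-butyl(chloro)diphenylsilane, CC(C)(C)[Si](Cl)(c1ccccc1)c1ccccc1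
Why: Statistical monosilylation of a symmetrical diol used in excess.

Step 5
Reactants: 8 4-[(tert-butyldiphenylsilyl)oxy]butan-1-ol
Product: 10 methyl (2E)-6-[(tert-butyldiphenylsilyl)oxy]hex-2-enoate, via aldehyde 9 (not isolated)
Conditions: TEMPO (cat.), PhI(OAc)2, CH2Cl2, rt; then Ph3P=CHCO2Me, rt
Reagents that add atoms: methyl (triphenylphosphoranylidene)acetate, COC(=O)C=P(c1ccccc1)(c1ccccc1)c1ccccc1
Why: Nitroxyl-catalysed oxidation to the aldehyde, then Wittig olefination with a stabilised ylide in the same flask, which should give the E-enoate.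

Step 6
Reactants: 6 (2R)-1-[(tert-butyldimethylsilyl)oxy]-2-methyl-5-(2-methyl-1,3-dioxolan-2-yl)pentan-3-one; 10 methyl (2E)-6-[(tert-butyldiphenylsilyl)oxy]hex-2-enoate
Product: 11 (4S,5R)-5-{(2R)-1-[(tert-butyldimethylsilyl)oxy]propan-2-yl}-4-{3-[(tert-butyldiphenylsilyl)oxy]propyl}-5-[2-(2-methyl-1,3-dioxolan-2-yl)ethyl]oxolan-2-one
Conditions: SmI2 (2.5 equiv), t-BuOH (2 equiv), THF, −78 → 0 °C
Reagents that add atoms: none
Why: Divalent samarium reduces ketone 6 to a ketyl radical anion that adds to the β-carbon of enoate 10 (C5–C8); a second electron gives a trivalent samarium enolate that t-BuOH protonates, and the tertiary samarium alkoxide then displaces methoxide from the ester (O6–C7). The closest known reaction type is the SmI2-mediated reductive coupling of ketones with β-substituted acrylates to cis-β,γ-substituted γ-butyrolactones. The ring closes by 5-exo-trig acyl substitution once the intermolecular bond is made. C5 is controlled by the arm stereocenter in a Felkin–Anh arrangement (CH2OTBS anti to the incoming enoate, hydrogen next to the C4 chain), which the non-coordinating silyl ether permits because no six-membered samarium chelate forms; such a chelate would expose the opposite ketyl face. C8 is controlled relative to C5 by a transition state in which samarium bridges the ketyl oxygen and the ester carbonyl, which places the silyloxypropyl group cis to the α-branched arm. The step needs these two facial selectivities and reduction of the ketone in preference to hydrodimerisation of the enoate, the latter favoured by low temperature and the proton source; minor diastereomers would be removed by chromatography at this stage.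

Step 7
Reactants: 11 lactone (name as in step 6)
Product: 13 (3S,4S,5R)-3-(prop-2-en-1-yl) derivative of 11 (allyl trans to the C4 side chain), via lithium enolate 12 (not isolated)
Conditions: LiN(i-Pr)2, THF, −78 °C; allyl bromide, −78 → −30 °C
Reagents that add atoms: allyl bromide, C=CCBr
Why: Alkylation of the lithium lactone enolate, the electrophile entering anti to the adjacent C4 substituent; this centre is formed again in step 10, so its configuration is not critical.

Step 8
Reactants: 13 α-allyl lactone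
Product: 15 (3S,4R,5S)-3-bromo-3-(prop-2-en-1-yl) lactone (same spatial arrangement as 13, Br anti to the C4 side chain; the C3 epimer serves equally), via potassium enolate 14 (not isolated)
Conditions: KN(SiMe3)2, THF, −78 °C; BrCl2C–CCl2Br, −78 °C
Reagents that add atoms: 1,2-dibromo-1,1,2,2-tetrachloroethane, ClC(Cl)(Br)C(Cl)(Cl)Br
Why: Electrophilic bromination of the fully substituted lactone enolate by a positive-bromine donor gives the tertiary α-bromo lactone needed for regiospecific enolate generation.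

Step 9
Reactants: 15 α-bromo-α-allyl lactone
Product: 16 (3S,4R,5S)-3-bromo-5-{(2R)-1-[(tert-butyldimethylsilyl)oxy]propan-2-yl}-4-{3-[(tert-butyldiphenylsilyl)oxy]propyl}-5-(3-oxobutyl)-3-(prop-2-en-1-yl)oxolan-2-one
Conditions: PPTS, acetone/H2O (10:1), 40 °C
Reagents that add atoms: water, O
Why: Mild acid-catalysed hydrolysis of the dioxolane under conditions that spare primary TBS and TBDPS ethers and the tertiary bromide.

Step 10
Reactants: 16 bromo keto lactone
Product: 17 (1R,2S,5R,8S)-5-{(2R)-1-[(tert-butyldimethylsilyl)oxy]propan-2-yl}-8-{3-[(tert-butyldiphenylsilyl)oxy]propyl}-2-hydroxy-2-methyl-1-(prop-2-en-1-yl)-6-oxabicyclo[3.2.1]octan-7-one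
Conditions: SmI2 (2.2 equiv), THF, −78 °C
Reagents that add atoms: none
Why: Samarium Reformatsky reaction: two-electron reduction of the C–Br bond gives a trivalent samarium lactone enolate that adds to the tethered methyl ketone (6-exo-trig aldol, C1–C2), the tether fixing C1 on the face of the C4 chain and a samarium bridge between enolate and ketone oxygens placing the C2–O bond gauche to C7 (equatorial OH, axial methyl) as the target requires.

Step 11
Reactants: 17 bicyclic hydroxy lactone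
Product: 18 2-O-triethylsilyl ether of 17
Conditions: TESOTf, 2,6-lutidine, CH2Cl2, −78 → 0 °C
Reagents that add atoms: triethylsilyl trifluoromethanesulfonate, CC[Si](CC)(CC)OS(=O)(=O)C(F)(F)F
Why: Silyl triflate silylation of the hindered tertiary alcohol under non-basic conditions avoids retro-aldol cleavage and later prevents this oxygen from displacing the primary iodide of step 15.

Step 12
Reactants: 18 silyl-protected bicyclic lactone
Product: 19 lactol, the 7-hydroxy-6-oxabicyclo[3.2.1]octane corresponding to 18 (mixture at C7)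
Conditions: i-Bu2AlH, CH2Cl2, −78 °C
Reagents that add atoms: none
Why: Half-reduction of a lactone with i-Bu2AlH at low temperature; the bridged lactol resists ring opening and hence over-reduction.

Step 13
Reactants: 19 lactol
Product: 20 (1S,2S,5R,8S)-5-{(2R)-1-[(tert-butyldimethylsilyl)oxy]propan-2-yl}-8-{3-[(tert-butyldiphenylsilyl)oxy]propyl}-2-methyl-1-(prop-2-en-1-yl)-2-[(triethylsilyl)oxy]-6-oxabicyclo[3.2.1]octane
Conditions: Et3SiH, BF3·OEt2, CH2Cl2, −78 → −40 °C
Reagents that add atoms: none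
Why: Ionic hydrogenation: BF3 ionises the lactol to the O6=C7 oxocarbenium ion, which Et3SiH reduces to the cyclic ether, while silyl ethers and the allyl group survive at low temperature.

Step 14
Reactants: 20 allyl ether
Product: 22 2-[(1S,2S,5R,8S)-5-{(2R)-1-[(tert-butyldimethylsilyl)oxy]propan-2-yl}-8-{3-[(tert-butyldiphenylsilyl)oxy]propyl}-2-methyl-2-[(triethylsilyl)oxy]-6-oxabicyclo[3.2.1]octan-1-yl]ethan-1-ol, via aldehyde 21 (not isolated)
Conditions: O3, CH2Cl2/MeOH, −78 °C; then NaBH4, −78 → 0 °C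
Reagents that add atoms: ozone, [O-][O+]=O
Why: Ozonolysis of the terminal alkene with reductive borohydride work-up removes one carbon and gives the primary alcohol directly.

Step 15
Reactants: 22 primary alcohol
Product: 23 1-(2-iodoethyl) compound corresponding to 22
Conditions: I2, PPh3, imidazole, CH2Cl2, 0 °C → rt
Reagents that add atoms: iodine, II
Why: Appel-type iodination, SN2 displacement of the alkoxyphosphonium ion by iodide at an unhindered primary carbon.

Step 16
Reactants: 24 (3E)-4-[(1R,5S)-2,5,6,6-tetramethylcyclohex-2-en-1-yl]but-3-en-2-one (cis-α-irone)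
Product: 27 (1E)-1-[(1R,5S)-2,5,6,6-tetramethylcyclohex-2-en-1-yl]but-1-en-3-yne, via lithium dienolate 25 (not isolated), via enol phosphate 26 (not isolated)
Conditions: LiN(i-Pr)2, THF, −78 °C; ClP(O)(OEt)2, −78 °C → rt; LiN(i-Pr)2 (2.2 equiv), −78 → 0 °C
Reagents that add atoms: none
Why: Kinetic deprotonation at the methyl group, O-phosphorylation and base-induced elimination of diethyl phosphate convert the methyl ketone into the terminal alkyne, low temperature and a small excess of base protecting the doubly allylic ring stereocenter.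

Step 17
Reactants: 27 enyne
Product: 29 (1E,3E)-1-iodo-2-methyl-4-[(1R,5S)-2,5,6,6-tetramethylcyclohex-2-en-1-yl]buta-1,3-diene, via dienylalane 28 (not isolated)
Conditions: Me3Al, Cp2ZrCl2 (cat.), CH2Cl2, rt; then I2, THF, −30 → 0 °C
Reagents that add atoms: trimethylaluminium, C[Al](C)C; iodine, II
Why: Zirconium-catalysed syn-carboalumination (Negishi carboalumination) puts methyl on the internal and aluminium on the terminal alkyne carbon, and iodinolysis with retention gives the E-trisubstituted vinyl iodide.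

Step 18
Reactants: 23 primary iodide; 29 dienyl iodide
Product: 32 (1S,2S,5R,8S)-5-{(2R)-1-[(tert-butyldimethylsilyl)oxy]propan-2-yl}-8-{3-[(tert-butyldiphenylsilyl)oxy]propyl}-2-methyl-1-{(3E,5E)-4-methyl-6-[(1R,5S)-2,5,6,6-tetramethylcyclohex-2-en-1-yl]hexa-3,5-dien-1-yl}-2-[(triethylsilyl)oxy]-6-oxabicyclo[3.2.1]octane, via alkyllithium 30 (not isolated), via lithium borinate 31 (not isolated)
Conditions: 23, t-BuLi (2.1 equiv), Et2O, −78 °C; B-MeO-9-BBN, THF, −78 °C → rt; then 29, Pd(dppf)Cl2 (cat.), AsPh3, aq. K3PO4, DMF, rt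
Reagents that add atoms: none
Why: Lithium–iodine exchange, trapping as the 9-BBN borinate and B-alkyl Suzuki–Miyaura coupling join the sp3 carbon to the dienyl iodide with retention of both olefin geometries.

Step 19
Reactants: 32 tris-silyl ether
Product: 33 (2R)-2-[(1S,2S,5R,8S)-8-{3-[(tert-butyldiphenylsilyl)oxy]propyl}-2-hydroxy-2-methyl-1-{(3E,5E)-4-methyl-6-[(1R,5S)-2,5,6,6-tetramethylcyclohex-2-en-1-yl]hexa-3,5-dien-1-yl}-6-oxabicyclo[3.2.1]octan-5-yl]propan-1-ol
Conditions: camphorsulfonic acid (cat.), MeOH/CH2Cl2, 0 °C → rt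
Reagents that add atoms: none
Why: Acid-catalysed methanolysis removes the primary TBS and the tertiary TES ether, while the much more acid-stable primary TBDPS ether stays.

Step 20
Reactants: 33 diol
Product: 34 (2S)-2-[(1S,2S,5R,8S)-8-{3-[(tert-butyldiphenylsilyl)oxy]propyl}-2-hydroxy-2-methyl-1-{(3E,5E)-4-methyl-6-[(1R,5S)-2,5,6,6-tetramethylcyclohex-2-en-1-yl]hexa-3,5-dien-1-yl}-6-oxabicyclo[3.2.1]octan-5-yl]propanal
Conditions: Dess–Martin periodinane, NaHCO3, CH2Cl2, 0 °C → rt
Reagents that add atoms: none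
Why: Buffered Dess–Martin oxidation converts the primary alcohol into the aldehyde without touching the tertiary alcohol or epimerising the hindered α-stereocenter.

Step 21
Reactants: 34 silyl-protected aldehyde
Product: 35 (2S)-2-[(1S,2S,5R,8S)-2-hydroxy-8-(3-hydroxypropyl)-2-methyl-1-{(3E,5E)-4-methyl-6-[(1R,5S)-2,5,6,6-tetramethylcyclohex-2-en-1-yl]hexa-3,5-dien-1-yl}-6-oxabicyclo[3.2.1]octan-5-yl]propanal (CNP0419303.1)
Conditions: HF·pyridine, pyridine, THF, 0 °C → rt
Reagents that add atoms: none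
Why: Fluoride cleavage of the TBDPS ether under buffered, weakly acidic conditions that should not epimerise the α-branched aldehyde; any tertiary TES ether left from step 19 is cleaved here too.

**Compound list**

1 | methyl (2R)-3-hydroxy-2-methylpropanoate | COC(=O)[C@H](C)CO | starting material
2 | methyl (2R)-3-[(tert-butyldimethylsilyl)oxy]-2-methylpropanoate | COC(=O)[C@H](C)CO[Si](C)(C)C(C)(C)C | intermediate
3 | (2R)-3-[(tert-butyldimethylsilyl)oxy]-N-methoxy-N,2-dimethylpropanamide | CON(C)C(=O)[C@H](C)CO[Si](C)(C)C(C)(C)C | intermediate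
4 | 2-(2-bromoethyl)-2-methyl-1,3-dioxolane | CC1(CCBr)OCCO1 | starting material
5 | [2-(2-methyl-1,3-dioxolan-2-yl)ethyl]magnesium bromide | CC1(CC[Mg]Br)OCCO1 | intermediate
6 | (2R)-1-[(tert-butyldimethylsilyl)oxy]-2-methyl-5-(2-methyl-1,3-dioxolan-2-yl)pentan-3-one | C[C@H](CO[Si](C)(C)C(C)(C)C)C(=O)CCC1(C)OCCO1 | intermediate
7 | butane-1,4-diol | OCCCCO | starting material
8 | 4-[(tert-butyldiphenylsilyl)oxy]butan-1-ol | OCCCCO[Si](c1ccccc1)(c1ccccc1)C(C)(C)C | intermediate
9 | 4-[(tert-butyldiphenylsilyl)oxy]butanal | O=CCCCO[Si](c1ccccc1)(c1ccccc1)C(C)(C)C | intermediate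
10 | methyl (2E)-6-[(tert-butyldiphenylsilyl)oxy]hex-2-enoate | COC(=O)/C=C/CCCO[Si](c1ccccc1)(c1ccccc1)C(C)(C)C | intermediate
11 | (4S,5R)-5-{(2R)-1-[(tert-butyldimethylsilyl)oxy]propan-2-yl}-4-{3-[(tert-butyldiphenylsilyl)oxy]propyl}-5-[2-(2-methyl-1,3-dioxolan-2-yl)ethyl]oxolan-2-one | C1C(=O)O[C@]([C@H](C)CO[Si](C)(C)C(C)(C)C)(CCC2(C)OCCO2)[C@H]1CCCO[Si](c2ccccc2)(c2ccccc2)C(C)(C)C | intermediate
12 | lithium enolate of 11 | C1=C(O[Li])O[C@]([C@H](C)CO[Si](C)(C)C(C)(C)C)(CCC2(C)OCCO2)[C@H]1CCCO[Si](c2ccccc2)(c2ccccc2)C(C)(C)C | intermediate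
13 | (3S,4S,5R)-3-(prop-2-en-1-yl) derivative of 11 | C=CC[C@@H]1C(=O)O[C@]([C@H](C)CO[Si](C)(C)C(C)(C)C)(CCC2(C)OCCO2)[C@H]1CCCO[Si](c2ccccc2)(c2ccccc2)C(C)(C)C | intermediate
14 | potassium enolate of 13 | C=CCC1=C(O[K])O[C@]([C@H](C)CO[Si](C)(C)C(C)(C)C)(CCC2(C)OCCO2)[C@H]1CCCO[Si](c2ccccc2)(c2ccccc2)C(C)(C)C | intermediate
15 | (3S,4R,5S)-3-bromo-3-(prop-2-en-1-yl) derivative of 11 | C=CC[C@@]1(Br)C(=O)O[C@]([C@H](C)CO[Si](C)(C)C(C)(C)C)(CCC2(C)OCCO2)[C@H]1CCCO[Si](c2ccccc2)(c2ccccc2)C(C)(C)C | intermediate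
16 | (3S,4R,5S)-3-bromo-5-{(2R)-1-[(tert-butyldimethylsilyl)oxy]propan-2-yl}-4-{3-[(tert-butyldiphenylsilyl)oxy]propyl}-5-(3-oxobutyl)-3-(prop-2-en-1-yl)oxolan-2-one | C=CC[C@@]1(Br)C(=O)O[C@]([C@H](C)CO[Si](C)(C)C(C)(C)C)(CCC(C)=O)[C@H]1CCCO[Si](c2ccccc2)(c2ccccc2)C(C)(C)C | intermediate
17 | (1R,2S,5R,8S)-5-{(2R)-1-[(tert-butyldimethylsilyl)oxy]propan-2-yl}-8-{3-[(tert-butyldiphenylsilyl)oxy]propyl}-2-hydroxy-2-methyl-1-(prop-2-en-1-yl)-6-oxabicyclo[3.2.1]octan-7-one | C=CC[C@]12C(=O)O[C@]([C@H](C)CO[Si](C)(C)C(C)(C)C)(CC[C@]1(C)O)[C@H]2CCCO[Si](c1ccccc1)(c1ccccc1)C(C)(C)C | intermediate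
18 | 2-O-triethylsilyl ether of 17 | C=CC[C@]12C(=O)O[C@]([C@H](C)CO[Si](C)(C)C(C)(C)C)(CC[C@]1(C)O[Si](CC)(CC)CC)[C@H]2CCCO[Si](c1ccccc1)(c1ccccc1)C(C)(C)C | intermediate
19 | lactol from 18 (7-hydroxy, both C7 epimers) | C=CC[C@]12C(O)O[C@]([C@H](C)CO[Si](C)(C)C(C)(C)C)(CC[C@]1(C)O[Si](CC)(CC)CC)[C@H]2CCCO[Si](c1ccccc1)(c1ccccc1)C(C)(C)C | intermediate
20 | (1S,2S,5R,8S)-5-{(2R)-1-[(tert-butyldimethylsilyl)oxy]propan-2-yl}-8-{3-[(tert-butyldiphenylsilyl)oxy]propyl}-2-methyl-1-(prop-2-en-1-yl)-2-[(triethylsilyl)oxy]-6-oxabicyclo[3.2.1]octane | C=CC[C@]12CO[C@]([C@H](C)CO[Si](C)(C)C(C)(C)C)(CC[C@]1(C)O[Si](CC)(CC)CC)[C@H]2CCCO[Si](c1ccccc1)(c1ccccc1)C(C)(C)C | intermediate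
21 | 1-(2-oxoethyl) compound from 20 | O=CC[C@]12CO[C@]([C@H](C)CO[Si](C)(C)C(C)(C)C)(CC[C@]1(C)O[Si](CC)(CC)CC)[C@H]2CCCO[Si](c1ccccc1)(c1ccccc1)C(C)(C)C | intermediate
22 | 1-(2-hydroxyethyl) compound (name as in step 14) | OCC[C@]12CO[C@]([C@H](C)CO[Si](C)(C)C(C)(C)C)(CC[C@]1(C)O[Si](CC)(CC)CC)[C@H]2CCCO[Si](c1ccccc1)(c1ccccc1)C(C)(C)C | intermediate
23 | 1-(2-iodoethyl) compound | ICC[C@]12CO[C@]([C@H](C)CO[Si](C)(C)C(C)(C)C)(CC[C@]1(C)O[Si](CC)(CC)CC)[C@H]2CCCO[Si](c1ccccc1)(c1ccccc1)C(C)(C)C | intermediate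
24 | (3E)-4-[(1R,5S)-2,5,6,6-tetramethylcyclohex-2-en-1-yl]but-3-en-2-one (cis-α-irone) | CC1=CC[C@H](C)C(C)(C)[C@@H]1/C=C/C(C)=O | starting material
25 | lithium dienolate of 24 | CC1=CC[C@H](C)C(C)(C)[C@@H]1/C=C/C(=C)O[Li] | intermediate
26 | diethyl (3E)-4-[(1R,5S)-2,5,6,6-tetramethylcyclohex-2-en-1-yl]buta-1,3-dien-2-yl phosphate | CC1=CC[C@H](C)C(C)(C)[C@@H]1/C=C/C(=C)OP(=O)(OCC)OCC | intermediate
27 | (1E)-1-[(1R,5S)-2,5,6,6-tetramethylcyclohex-2-en-1-yl]but-1-en-3-yne | CC1=CC[C@H](C)C(C)(C)[C@@H]1/C=C/C#C | intermediate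
28 | dimethyl{(1E,3E)-2-methyl-4-[(1R,5S)-2,5,6,6-tetramethylcyclohex-2-en-1-yl]buta-1,3-dien-1-yl}alumane | CC1=CC[C@H](C)C(C)(C)[C@@H]1/C=C/C(C)=C/[Al](C)C | intermediate
29 | (1E,3E)-1-iodo-2-methyl-4-[(1R,5S)-2,5,6,6-tetramethylcyclohex-2-en-1-yl]buta-1,3-diene | CC1=CC[C@H](C)C(C)(C)[C@@H]1/C=C/C(C)=C/I | intermediate
30 | alkyllithium from 23 (1-(2-lithioethyl) compound) | [Li]CC[C@]12CO[C@]([C@H](C)CO[Si](C)(C)C(C)(C)C)(CC[C@]1(C)O[Si](CC)(CC)CC)[C@H]2CCCO[Si](c1ccccc1)(c1ccccc1)C(C)(C)C | intermediate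
31 | lithium B-alkyl-B-methoxy-9-borabicyclo[3.3.1]nonan-9-uide from 30 | [Li+].CO[B-]1(CC[C@]34CO[C@]([C@H](C)CO[Si](C)(C)C(C)(C)C)(CC[C@]3(C)O[Si](CC)(CC)CC)[C@H]4CCCO[Si](c5ccccc5)(c5ccccc5)C(C)(C)C)C2CCCC1CCC2 | intermediate
32 | coupled tris-silyl ether (name as in step 18) | CC1=CC[C@H](C)C(C)(C)[C@@H]1/C=C/C(C)=C/CC[C@]12CO[C@]([C@H](C)CO[Si](C)(C)C(C)(C)C)(CC[C@]1(C)O[Si](CC)(CC)CC)[C@H]2CCCO[Si](c1ccccc1)(c1ccccc1)C(C)(C)C | intermediate
33 | diol TBDPS ether (name as in step 19) | CC1=CC[C@H](C)C(C)(C)[C@@H]1/C=C/C(C)=C/CC[C@]12CO[C@]([C@H](C)CO)(CC[C@]1(C)O)[C@H]2CCCO[Si](c1ccccc1)(c1ccccc1)C(C)(C)C | intermediate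
34 | aldehyde TBDPS ether (name as in step 20) | CC1=CC[C@H](C)C(C)(C)[C@@H]1/C=C/C(C)=C/CC[C@]12CO[C@]([C@H](C)C=O)(CC[C@]1(C)O)[C@H]2CCCO[Si](c1ccccc1)(c1ccccc1)C(C)(C)C | intermediate
35 | (2S)-2-[(1S,2S,5R,8S)-2-hydroxy-8-(3-hydroxypropyl)-2-methyl-1-{(3E,5E)-4-methyl-6-[(1R,5S)-2,5,6,6-tetramethylcyclohex-2-en-1-yl]hexa-3,5-dien-1-yl}-6-oxabicyclo[3.2.1]octan-5-yl]propanal | CC1=CC[C@H](C)C(C)(C)[C@@H]1/C=C/C(C)=C/CC[C@]12CO[C@]([C@H](C)C=O)(CC[C@]1(C)O)[C@H]2CCCO | target

**Step count.** 21 steps in total. The longest linear sequence is 17 steps (steps 1–3, 6–15, 18–21); steps 4–5 and 16–17 are side branches.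

**Steps most likely to fail**

1. Step 6. The radical addition joins two hindered partners, so pinacol coupling or hydrodimerisation of the enoate may compete, and the facial selectivity at C5 (Felkin–Anh against the opposite face) or at C8 may be low. The fallback is ionic and stepwise; it sets out from ketone 6 and returns at lactone 11. Lithium methyl propiolate (methyl propiolate, LiN(i-Pr)2, THF, −78 °C) is added to 6 to give methyl (4S)-4-hydroxy-4-{(2R)-1-[(tert-butyldimethylsilyl)oxy]propan-2-yl}-6-(2-methyl-1,3-dioxolan-2-yl)hex-2-ynoate F1, the acetylide following the same Felkin–Anh sense. The Grignard reagent [3-(tert-butyldiphenylsilyloxy)propyl]magnesium bromide F2, made from commercial (3-bromopropoxy)(tert-butyl)diphenylsilane and Mg, is then added with CuI; cuprate syn-addition to the ynoate places the ester cis to the carbinol, and the adduct lactonises to 5-{(2R)-1-[(tert-butyldimethylsilyl)oxy]propan-2-yl}-4-{3-[(tert-butyldiphenylsilyl)oxy]propyl}-5-[2-(2-methyl-1,3-dioxolan-2-yl)ethyl]furan-2(5H)-one F3. Hydrogenation (H2, Pd/C, EtOAc) from the face opposite the α-branched arm should give 11. Each stereocenter is set in its own step, so diastereomers can be separated one at a time.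

2. Step 10. At the congested C1–C2 bond, protonation of the samarium enolate (simple debromination) or retro-aldol cleavage may outrun ring closure, or the C2 epimer may form through a non-bridged transition state. The fallback is a cationic ring closure that needs neither the bromide nor the free ketone; it sets out from allyl lactone 13 and returns at 17. Enolisation and silylation (LiN(i-Pr)2, Me3SiCl, THF, −78 °C) give the O-trimethylsilyl ketene acetal of 13 F4. With Me3SiOTf (cat.) in CH2Cl2 at −78 °C the dioxolane opens to an oxocarbenium ion, which the ketene acetal attacks (Mukaiyama-type acetal alkylation), giving after work-up the 2-O-(2-hydroxyethyl) ether of 17 F5. Appel iodination (I2, PPh3, imidazole) gives the 2-O-(2-iodoethyl) ether of 17 F6, and zinc dust in ethanol removes the iodoethyl group by reductive β-elimination to release 17. The C2 configuration would be checked at this point.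

3. Step 18. Lithium–iodine exchange may be incomplete or accompanied by Wurtz-type coupling, the borinate may protodeboronate before transmetalation, or the dienyl iodide may isomerise under prolonged coupling. The fallback makes the organoboron partner by hydroboration instead of lithiation; it sets out from iodide 23 and returns at 32. E2 elimination (KOt-Bu, THF, 0 °C) gives the 1-ethenyl compound F7. Hydroboration with 9-BBN (THF, rt) gives the B-alkyl-9-borabicyclo[3.3.1]nonane F8, which is coupled in the same flask with 29 (Pd(dppf)Cl2, AsPh3, aq. Cs2CO3, DMF, rt) to give 32.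

**Further compounds**

F1 | step 6 | methyl (4S)-4-hydroxy-4-{(2R)-1-[(tert-butyldimethylsilyl)oxy]propan-2-yl}-6-(2-methyl-1,3-dioxolan-2-yl)hex-2-ynoate | COC(=O)C#C[C@@](O)([C@H](C)CO[Si](C)(C)C(C)(C)C)CCC1(C)OCCO1
F2 | step 6 | [3-(tert-butyldiphenylsilyloxy)propyl]magnesium bromide | Br[Mg]CCCO[Si](c1ccccc1)(c1ccccc1)C(C)(C)C
F3 | step 6 | 5-{(2R)-1-[(tert-butyldimethylsilyl)oxy]propan-2-yl}-4-{3-[(tert-butyldiphenylsilyl)oxy]propyl}-5-[2-(2-methyl-1,3-dioxolan-2-yl)ethyl]furan-2(5H)-one (C5 as in 11) | O=C1O[C@]([C@H](C)CO[Si](C)(C)C(C)(C)C)(CCC2(C)OCCO2)C(CCCO[Si](c2ccccc2)(c2ccccc2)C(C)(C)C)=C1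
F4 | step 10 | O-trimethylsilyl ketene acetal of 13 | C=CCC1=C(O[Si](C)(C)C)O[C@]([C@H](C)CO[Si](C)(C)C(C)(C)C)(CCC2(C)OCCO2)[C@H]1CCCO[Si](c2ccccc2)(c2ccccc2)C(C)(C)C
F5 | step 10 | 2-O-(2-hydroxyethyl) ether of 17 | C=CC[C@]12C(=O)O[C@]([C@H](C)CO[Si](C)(C)C(C)(C)C)(CC[C@]1(C)OCCO)[C@H]2CCCO[Si](c1ccccc1)(c1ccccc1)C(C)(C)C
F6 | step 10 | 2-O-(2-iodoethyl) ether of 17 | C=CC[C@]12C(=O)O[C@]([C@H](C)CO[Si](C)(C)C(C)(C)C)(CC[C@]1(C)OCCI)[C@H]2CCCO[Si](c1ccccc1)(c1ccccc1)C(C)(C)C
F7 | step 18 | 1-ethenyl analogue of 20 | C=C[C@]12CO[C@]([C@H](C)CO[Si](C)(C)C(C)(C)C)(CC[C@]1(C)O[Si](CC)(CC)CC)[C@H]2CCCO[Si](c1ccccc1)(c1ccccc1)C(C)(C)C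
F8 | step 18 | B-alkyl-9-borabicyclo[3.3.1]nonane from F7 | B1(CC[C@]34CO[C@]([C@H](C)CO[Si](C)(C)C(C)(C)C)(CC[C@]3(C)O[Si](CC)(CC)CC)[C@H]4CCCO[Si](c5ccccc5)(c5ccccc5)C(C)(C)C)C2CCCC1CCC2
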